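Readings and results are simulated for substances that don't exist; scatter was added.

Late in Sunday's run nothing climbs: target reads 94.3% at 30.0 s and 93.8% at 90.0 s, with starting material standing beside it. I follow one molecule of solid substrate: it becomes target by passing the cycle once, and each passage takes one coupling partner, so its chance is what I call the partner ceiling, the charge of coupling partner over the charge of solid substrate, held at the whole charge. Sunday's ceiling is 94.6%, close to those readings, while Tuesday's 140% exceeds the whole charge, so there solid substrate is the limiting reagent, and target reads 100.2%.

| setting | Tuesday's | Sunday's | flask |
|---|---|---|---|
| solid substrate | 0.0025 M | 0.0037 M | 0.0050 M |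
| coupling partner | 3.5 mM (fed, over 2.5 s) | 3.5 mM (fed, over 2.5 s) | 3.50 mM (fed, over 2.5 s) |
| free catalyst | 10 µM | 10 µM | 10 µM |
| remark | run made earlier; the fed solution adds 1.0 times the starting volume | run made earlier; the fed solution adds 1.0 times the starting volume | the fed solution adds 1.0 times the starting volume |
| time |  |  | 2.5 min |

| run | time / s | target / % | starting material / % |
|---|---|---|---|
| Tuesday's | 10.0 | 97.6 | 2.0 |
| Tuesday's | 15.0 | 99.4 | 0 |
| Tuesday's | 40.0 | 99.5 | 0.2 |
| Tuesday's | 90.0 | 100.2 | 0 |
| Sunday's | 12.0 | 95.0 | 5.7 |
| Sunday's | 30.0 | 94.3 | 5.9 |
| Sunday's | 60.0 | 94.3 | 5.0 |
| Sunday's | 90.0 | 93.8 | 5.5 |

(readings scatter by 0.5 percentage points)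

- every charge counts on the volume at the start, and the solution that is fed holds the whole dose
- solid, in amounts per volume of the solution: solid substrate
- the earlier runs were read with a standard deviation of 0.5 percentage points
- what may be going on: coupling partner + free catalyst -> catalyst intermediate A; starting material + catalyst intermediate A -> catalyst intermediate B; catalyst intermediate B -> catalyst intermediate C; catalyst intermediate C -> free catalyst + target; solid substrate <-> starting material
- at the start none of the solid substrate is in solution
- what has only dissolved of solid substrate counts as not reacted
- the reaction counts as stopped when no species that holds the solid substrate changes by six tenths of a point or more over the second half of the time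
- starting material means what is dissolved; the solid is not counted in it

* the state of affairs at 2.5 min: stopped, and by what, or still going (for what has run out or reacted, a solid counts together with what of it has only dissolved) (the coupling partner has run out first / no working catalyst is left / it is still moving / all of the solid substrate has reacted / forward and back rates have come level)
* how much target there is at 2.5 min, in percent of the solid substrate charged
* how much starting material there is at 2.5 min, in percent of the solid substrate charged

To whoever takes over: this flask holds 0.0050 M of solid substrate under a feed of coupling partner, so its partner ceiling, coupling partner over solid substrate, is 70.0%. At 2.5 min I expect that much target and the remaining 30.0% as dissolved starting material, with no solid, as Sunday's readings at 12.0 s add up to 100.7%. That this remainder, 0.750 mM in the doubled volume against Sunday's 0.100 mM, also dissolves is my wager, for the readings of neither earlier run give a figure for the solubility.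

The forecast, which parts from my reckoning on the starting material, said the coupling partner has run out first and gave 69.8% of target and 15% of starting material, with the remark “The solubility ceiling is unknown”.

At 2.5 min the flask shows this: the coupling partner has run out first, with 0% of it left, 70.0% of target and 30.0% of starting material.

    coupling partner + free catalyst → catalyst intermediate A (k = 8.60 × 10⁶ /M/s)
    starting material + catalyst intermediate A → catalyst intermediate B (k = 1.20 × 10⁵ /M/s)
    catalyst intermediate B → catalyst intermediate C (k = 110 /s)
    catalyst intermediate C → free catalyst + target (k = 450 /s)
    solid substrate ⇌ starting material, rate k5*(cs5 - [starting material]) while solid is left; crystals form when [starting material] > cs5 (solubility = 4.00 mM, k = 0.150 /s)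

At 0.0417 min, as the feed ended, the flask still held 59.7% as solid substrate while 53.1% of the catalyst stood as catalyst intermediate A and 37.4% as catalyst intermediate B. By 0.500 min target stood at 70.0%, the ceiling of 70.0%, and by 1.25 min coupling partner and solid substrate stood at 0% and 0%, with 100% of the catalyst free. The neighbouring flask with 0.0085 M of solid substrate has a ceiling of 41.2% and ends with 41.2% of target.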